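## Retrosynthetic overview
1. The target comes from its E-cinnamate methyl ester by 1,2-reduction of the ester in the last step.
2. The cinnamate comes from a homopropargyl pyridazinyl ether. One intramolecular alkyne/1,2-diazine [4+2] with loss of N2 forms C3a–C7a and C4–C5, so ring B (benzo) and ring C (dihydrofuran) appear together. The sacrificial pyridazine supplies C5–C7a with the OMe and acrylate already in place.
3. The ether comes from SNAr of the anti-alkynol alkoxide on a 3-chloropyridazine. This forms the O1–C7a bond and leaves the carbinol C–O bond untouched.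
4. The anti-(1S,2S)-alkynol comes from veratraldehyde and (R)-but-3-yn-2-yl mesylate; the allenylzinc addition sets C2 and C3. The chloropyridazine comes from 3,6-dichloro-4-methoxypyridazine and methyl acrylate by a site-selective Heck reaction.
5. Ring order: ring A is bought, and rings B and C form simultaneously in step 5.

Assumption: the SMILES is read as the (2S,3S)-trans, E compound (benzofuran numbering), and the four carbon building blocks are taken as catalogue items.

## Route

Step 1
Reactants: 1 (R)-but-3-yn-2-ol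
Product: 2 (R)-but-3-yn-2-yl methanesulfonate
Conditions: MsCl (1.2 equiv), Et3N (1.5 equiv), CH2Cl2, −78 to 0 °C
Reagents that add atoms: methanesulfonyl chloride, CS(=O)(=O)Cl
Why: Simple O-sulfonylation (mesylation) breaks only the O–H bond, so the R configuration is kept and the alcohol becomes a leaving group for the palladium step.

Step 2
Reactants: 2 (R)-but-3-yn-2-yl methanesulfonate; 3 3,4-dimethoxybenzaldehyde (veratraldehyde)
Product: 5 (1S,2S)-1-(3,4-dimethoxyphenyl)-2-methylbut-3-yn-1-ol, via allenylzinc mesylate 4 (not isolated)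
Conditions: Pd(OAc)2 (5 mol %), PPh3 (5 mol %), Et2Zn (3 equiv), THF, −78 to −20 °C; aq. NH4Cl
Reagents that add atoms: none
Why: In this Marshall–Tamaru allenylzinc addition, zerovalent palladium displaces the mesylate anti (SN2′), Et2Zn takes over the allenyl group with retention to give configurationally stable (P)-4, and 4 adds through a closed six-membered SE2′ transition state with the aryl group turned away from the allenyl methyl, so the methyl-bearing carbon (S) comes from 2 by centre-to-axis-to-centre transfer and the carbinol carbon (S) from the anti-selective transition state (about 85:15 anti:syn expected for an aryl aldehyde, minor isomer removed on silica).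

Step 3
Reactants: 6 3,6-dichloro-4-methoxypyridazine; 7 methyl acrylate
Product: 8 methyl (E)-3-(6-chloro-5-methoxypyridazin-3-yl)prop-2-enoate
Conditions: Pd(P(t-Bu)3)2 (3 mol %), Cy2NMe (1.2 equiv), 7 (1.1 equiv), 1,4-dioxane, 90 °C
Reagents that add atoms: none
Why: In this Mizoroki–Heck reaction, oxidative addition goes to the C6–Cl bond, which is unhindered and not fed by the methoxy donor, while C3–Cl (ortho to OMe) stays, and syn insertion/syn β-hydride elimination gives the E-acrylate.

Step 4
Reactants: 5 (1S,2S)-1-(3,4-dimethoxyphenyl)-2-methylbut-3-yn-1-ol; 8 methyl (E)-3-(6-chloro-5-methoxypyridazin-3-yl)prop-2-enoate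
Product: 10 methyl (E)-3-(6-{[(1S,2S)-1-(3,4-dimethoxyphenyl)-2-methylbut-3-yn-1-yl]oxy}-5-methoxypyridazin-3-yl)prop-2-enoate, via sodium alkoxide 9 (not isolated)
Conditions: NaH (1.05 equiv), THF, 0 °C; then 8, 0 °C to rt
Reagents that add atoms: none
Why: SNAr (addition–elimination) occurs at the only remaining C–Cl, activated by the adjacent ring nitrogen and the para-type acrylate, and because the bond made is O–C(heteroaryl), both stereocentres of 5 carry over unchanged.

Step 5
Reactants: 10 methyl (E)-3-(6-{[(1S,2S)-1-(3,4-dimethoxyphenyl)-2-methylbut-3-yn-1-yl]oxy}-5-methoxypyridazin-3-yl)prop-2-enoate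
Product: 12 methyl (E)-3-[(2S,3S)-2-(3,4-dimethoxyphenyl)-7-methoxy-3-methyl-2,3-dihydro-1-benzofuran-5-yl]prop-2-enoate, via diazabarrelene cycloadduct 11 (not isolated)
Conditions: 1,3,5-triisopropylbenzene (0.02 M), BHT (10 mol %), Ar, base-washed glass, 175 °C, 24–48 h
Reagents that add atoms: none
Why: This is an intramolecular inverse-electron-demand Diels–Alder reaction of the tethered terminal alkyne across the two carbon termini of the 1,2-diazine followed by retro-Diels–Alder loss of N2 (a reaction type known for 3-(but-3-ynyloxy)pyridazines), in which the new bonds C3a–C7a and C4–C5 close the dihydrofuran and the carbocycle in the same event, the three-atom tether fixes the regiochemistry, the acrylate lowers the diazine LUMO, the two tether substituents favour the reactive rotamer, both facial adducts 11 collapse to the same arene, and the spectator stereocentres turn anti-5 into the trans-(2S,3S) ring.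

Step 6
Reactants: 12 methyl (E)-3-[(2S,3S)-2-(3,4-dimethoxyphenyl)-7-methoxy-3-methyl-2,3-dihydro-1-benzofuran-5-yl]prop-2-enoate
Product: 14 (E)-3-[(2S,3S)-2-(3,4-dimethoxyphenyl)-7-methoxy-3-methyl-2,3-dihydro-1-benzofuran-5-yl]prop-2-en-1-ol, via enal 13 (not isolated)
Conditions: i-Bu2AlH (2.5 equiv), CH2Cl2, −78 °C; aq. KNaC4H4O6
Reagents that add atoms: none
Why: 1,2-Reduction of the α,β-unsaturated ester with i-Bu2AlH runs through the enal to the allylic alcohol without touching the E-alkene, the aryl ethers or the stereocentres.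

## Compound list
1 | (R)-but-3-yn-2-ol | C[C@@H](O)C#C | starting material
2 | (R)-but-3-yn-2-yl methanesulfonate | C[C@@H](OS(C)(=O)=O)C#C | intermediate
3 | 3,4-dimethoxybenzaldehyde (veratraldehyde) | COc1ccc(C=O)cc1OC | starting material
4 | (P)-buta-1,2-dien-1-ylzinc methanesulfonate (axis aS; not isolated) | CC([H])=[C@@]=C([H])[Zn]OS(C)(=O)=O | intermediate
5 | (1S,2S)-1-(3,4-dimethoxyphenyl)-2-methylbut-3-yn-1-ol (anti) | COc1ccc([C@@H](O)[C@@H](C)C#C)cc1OC | intermediate
6 | 3,6-dichloro-4-methoxypyridazine | COc1cc(Cl)nnc1Cl | starting material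
7 | methyl acrylate | C=CC(=O)OC | starting material
8 | methyl (E)-3-(6-chloro-5-methoxypyridazin-3-yl)prop-2-enoate | COC(=O)/C=C/c1cc(OC)c(Cl)nn1 | intermediate
9 | sodium (1S,2S)-1-(3,4-dimethoxyphenyl)-2-methylbut-3-yn-1-olate (not isolated) | COc1ccc([C@@H]([O-])[C@@H](C)C#C)cc1OC.[Na+] | intermediate
10 | methyl (E)-3-(6-{[(1S,2S)-1-(3,4-dimethoxyphenyl)-2-methylbut-3-yn-1-yl]oxy}-5-methoxypyridazin-3-yl)prop-2-enoate | COC(=O)/C=C/c1cc(OC)c(O[C@H](c2ccc(OC)c(OC)c2)[C@@H](C)C#C)nn1 | intermediate
11 | 2,3-diazabicyclo[2.2.2]octa-2,5,7-triene cycloadduct fused to the new oxolane; bridges N=N, C(OMe)=CH and C=CH; bridgeheads carry O1 and the acrylate; both facial diastereomers, so bridgeheads are left unspecified (not isolated) | COC(=O)/C=C/C12N=NC3(O[C@H](c4ccc(OC)c(OC)c4)[C@@H](C)C3=C1)C(OC)=C2 | intermediate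
12 | methyl (E)-3-[(2S,3S)-2-(3,4-dimethoxyphenyl)-7-methoxy-3-methyl-2,3-dihydro-1-benzofuran-5-yl]prop-2-enoate | COc1ccc([C@H]2Oc3c(OC)cc(/C=C/C(=O)OC)cc3[C@@H]2C)cc1OC | intermediate
13 | (E)-3-[(2S,3S)-2-(3,4-dimethoxyphenyl)-7-methoxy-3-methyl-2,3-dihydro-1-benzofuran-5-yl]prop-2-enal (not isolated) | COc1ccc([C@H]2Oc3c(OC)cc(/C=C/C=O)cc3[C@@H]2C)cc1OC | intermediate
14 | (E)-3-[(2S,3S)-2-(3,4-dimethoxyphenyl)-7-methoxy-3-methyl-2,3-dihydro-1-benzofuran-5-yl]prop-2-en-1-ol (CNP0330626.1) | COc1ccc([C@H]2Oc3c(OC)cc(/C=C/CO)cc3[C@@H]2C)cc1OC | target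

## Step count and risks
Total step count: 6. Longest linear sequence: 5 (steps 1, 2, 4, 5, 6).

**Most likely to fail, first: step 5.** The diazine carries two alkoxy donors. The electron-rich secondary benzylic pyridazinyl ether may therefore fragment before it cycloadds, either by retro-ene loss of the pyridazinone or by ionisation at C2.

The fallback changes the dienophile and the way aromaticity is reached. It sets out from 10 and comes back at 12.
- Semihydrogenation of 10 (H2, 1 atm, Pd/CaCO3 poisoned with Pb(OAc)2, quinoline, EtOAc) gives the terminal alkene ether F1.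
- The higher-lying π level of F1 should let the intramolecular [4+2] run at about 140 °C in chlorobenzene (sealed tube), giving the diazabicyclooctadiene adduct F2.
- F2 loses N2 to give the 3a,4-dihydrobenzofuran diene F3. Both rings still form in one event.
- DDQ (1.0 equiv, toluene, 0 °C) added to the cooled flask aromatises F3 to 12. This should be much faster than attack at the benzylic C2–H.

**Second: step 3.** Risks are incomplete C6/C3 discrimination, double Heck reaction, and binding of palladium by the diazine.

The fallback separates the two chlorides by a polar mechanism first. It sets out from 6 and comes back at 8.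
- NaSMe (1.0 equiv, THF, −20 °C) attacks C6, because that Meisenheimer adduct puts no charge on the OMe-bearing carbon. This gives 3-chloro-4-methoxy-6-(methylthio)pyridazine F4, whose structure is checked by NOE.
- A Liebeskind–Srogl-type desulfitative coupling of F4 follows, with methyl (E)-3-(tributylstannyl)acrylate, Pd(PPh3)4 (5 mol %) and Cu(O2CC4H3S) (2 equiv) in THF at 50 °C. It activates only the C–S bond and gives 8.

**Third: step 4.** The hindered secondary alkoxide may instead add to the acrylate, transesterify, or exchange the ring OMe.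

The fallback carries the side chain at the alcohol oxidation level, so no base-sensitive acceptor is present. It sets out from 6 and comes back at 14.
- Suzuki–Miyaura coupling of 6 with commercial (E)-3-(tert-butyldimethylsilyloxy)prop-1-enylboronic acid pinacol ester (PdCl2(dppf), K2CO3, dioxane–H2O, 70 °C) gives the silyl ether chloropyridazine F5.
- Alkoxide 9 (THF–DMF, up to 60 °C) converts F5 into the alkynyl silyl ether pyridazine F6.
- Heating F6 (1,3,5-triisopropylbenzene, about 200 °C, since this diazine is less activated) gives the silylated diazabarrelene adduct F7.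
- F7 loses N2 to give the silyl-protected target F8, and n-Bu4NF (THF, 0 °C) releases 14.

## Further compounds
F1 | step 5 | methyl (E)-3-(6-{[(1S,2S)-1-(3,4-dimethoxyphenyl)-2-methylbut-3-en-1-yl]oxy}-5-methoxypyridazin-3-yl)prop-2-enoate | COC(=O)/C=C/c1cc(OC)c(O[C@H](c2ccc(OC)c(OC)c2)[C@@H](C)C=C)nn1
F2 | step 5 | 2,3-diazabicyclo[2.2.2]octa-2,5-diene cycloadduct fused to the oxolane (new ring carbons unspecified) | COC(=O)/C=C/C12N=NC3(O[C@H](c4ccc(OC)c(OC)c4)[C@@H](C)C3C1)C(OC)=C2
F3 | step 5 | methyl (E)-3-[(2S,3S)-2-(3,4-dimethoxyphenyl)-7-methoxy-3-methyl-2,3,3a,4-tetrahydro-1-benzofuran-5-yl]prop-2-enoate | COC(=O)/C=C/C1=CC(OC)=C2O[C@H](c3ccc(OC)c(OC)c3)[C@@H](C)C2C1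
F4 | step 3 | 3-chloro-4-methoxy-6-(methylthio)pyridazine | COc1cc(SC)nnc1Cl
F5 | step 4 | 6-[(E)-3-(tert-butyldimethylsilyloxy)prop-1-enyl]-3-chloro-4-methoxypyridazine | COc1cc(/C=C/CO[Si](C)(C)C(C)(C)C)nnc1Cl
F6 | step 4 | 6-[(E)-3-(tert-butyldimethylsilyloxy)prop-1-enyl]-3-{[(1S,2S)-1-(3,4-dimethoxyphenyl)-2-methylbut-3-yn-1-yl]oxy}-4-methoxypyridazine | COc1cc(/C=C/CO[Si](C)(C)C(C)(C)C)nnc1O[C@H](c2ccc(OC)c(OC)c2)[C@@H](C)C#C
F7 | step 4 | silylated 2,3-diazabicyclo[2.2.2]octa-2,5,7-triene cycloadduct (bridgeheads unspecified) | CC(C)(C)[Si](C)(C)OC/C=C/C12N=NC3(O[C@H](c4ccc(OC)c(OC)c4)[C@@H](C)C3=C1)C(OC)=C2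
F8 | step 4 | tert-butyldimethylsilyl ether of 14 | COc1ccc([C@H]2Oc3c(OC)cc(/C=C/CO[Si](C)(C)C(C)(C)C)cc3[C@@H]2C)cc1OC
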